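A direct plan would close the 14-membered ring by an intramolecular Horner–Wadsworth–Emmons reaction of the open-chain phosphonate aldehyde A4 to the macrocyclic enoate A5, and would then reduce the ester.
A4 would be built in a line: C1 would be set by (−)-sparteine-mediated lithiation of the carbamate A1 and borylation with the allylboronate A2, and the side chain would be put onto the resulting boronic ester A3 by a Zweifel olefination.
Weak point 1, the ring closure by olefination: the entropically costly macrocyclisation would coincide with the creation of the trisubstituted C7=C8 olefin, so high dilution and the E/Z outcome of an α-alkyl phosphonoacetate in a cyclic transition state would both have to go right at the last C–C bond.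
Weak point 2, the creation of C1 by lithiation–borylation: it would need a stoichiometric chiral diamine, hours of s-BuLi at −78 °C beside a primary chloride, and reagent control alone for the only stereocentre.
Weak point 3, the attachment of the side chain to the hindered boronic ester A3 and the alkylation of phosphonoacetate by a homoallylic chloride prone to elimination: two more C–C bonds in the longest chain only to decorate C1 and to arm the ring closure.

Retrosynthetic overview (cembrane numbering: C1 stereocentre; ring olefins C3=C4, C7=C8, C11=C12; C19 is the CH2OH carbon on C8):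
1. The allylic alcohol C7=C8–C19–OH would be made last, by a sulfoxide–sulfenate [2,3] shift of the macrocyclic allyl sulfide 24 (sulfur on C7, exocyclic C8=C19).
2. The only ring would be closed before that at the C6–C7 sp3–sp3 bond, by intramolecular α-alkylation of the lithiated 2-pyridyl allyl sulfide 22; C7=C8 does not yet exist, so no olefin geometry is at stake in the ring closure.
3. 22 would come from alkenyl iodide 15 and iodide 19 by Negishi coupling at C10–C11; in 15 the Z olefin C3=C4 would come from a Still–Wittig shift and the E olefin C11=C12 from carboalumination of an alkyne.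
4. C1 with its complete side chain, C2, C3 and C12 to C14 would come from limonene-1,2-diol 1 in two steps (allylic lithiation with prenylation, then glycol cleavage to keto aldehyde 5).
5. The stereocentre is thus taken from the chiral pool, ring closure and olefin geometry are uncoupled, and the sulfur that enables ring closure is exchanged for the C19 hydroxyl in the last step, without protecting group or ester reduction.

Key step: step 12

Remark on the chemistry: 1, 2 and 16 are taken as commercial; the E preference of the [2,3] shift of 2-substituted allyl sulfoxides is assumed to hold inside the 14-membered ring.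

Step 1
Reactants: 1 (1S,2S,4R)-1-methyl-4-(prop-1-en-2-yl)cyclohexane-1,2-diol; 2 1-bromo-3-methylbut-2-ene
Product: 4 (1S,2S,4R)-1-methyl-4-(6-methylhepta-1,5-dien-2-yl)cyclohexane-1,2-diol, via trilithiated diol 3 (not isolated)
Conditions: n-BuLi (3.3 equiv), TMEDA, hexane/Et2O, 0 → 23 °C; 2, −78 → 0 °C; H2O
Reagents that add atoms: none
Why: Allylic lithiation of the isopropenyl methyl group (the two alkoxides are spectators, as in dianion chemistry of isopropenyl carbinols) gives a 2-substituted allyllithium with equivalent termini, so SN2 alkylation by the primary allylic bromide should install the whole side chain in one step, with the ring stereocentre carried over from the chiral pool.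

Step 2
Reactants: 4 (1S,2S,4R)-1-methyl-4-(6-methylhepta-1,5-dien-2-yl)cyclohexane-1,2-diol
Product: 5 (3R)-3-(6-methylhepta-1,5-dien-2-yl)-6-oxoheptanal
Conditions: NaIO4, THF/H2O, 0 → 23 °C
Reagents that add atoms: none
Why: Malaprade glycol cleavage should open the six-membered ring to the aldehyde (future C3) and the methyl ketone (future C12, its methyl becoming C11) without touching the olefins or the stereocentre.

Step 3
Reactants: 5 (3R)-3-(6-methylhepta-1,5-dien-2-yl)-6-oxoheptanal
Product: 7 (5R,7RS)-8-methyl-5-(6-methylhepta-1,5-dien-2-yl)-7-[(trimethylsilyl)oxy]non-8-en-2-one, via bromomagnesium alkoxide 6 (not isolated)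
Conditions: CH2=C(CH3)MgBr (1.1 equiv), THF, −78 °C; then Me3SiCl, −78 → 0 °C; aq. NaHCO3
Reagents that add atoms: prop-1-en-2-ylmagnesium bromide, CC(=C)[Mg]Br; chlorotrimethylsilane, C[Si](C)(C)Cl
Why: Chemoselective Grignard addition to the aldehyde (the methyl ketone is much slower at −78 °C) with O-silylation in the same flask should give the protected isopropenyl carbinol; the new carbinol centre forms as a mixture that is erased in step 6.

Step 4
Reactants: 7 (5R,7RS)-8-methyl-5-(6-methylhepta-1,5-dien-2-yl)-7-[(trimethylsilyl)oxy]non-8-en-2-one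
Product: 10 (3RS,5R)-2-methyl-5-(6-methylhepta-1,5-dien-2-yl)non-1-en-8-yn-3-ol, via enol phosphate 8 (not isolated), via silylated alkyne 9 (not isolated)
Conditions: LiN(i-Pr)2 (1.1 equiv), THF, −78 °C; ClP(O)(OEt)2, −78 → 23 °C; LiN(i-Pr)2 (2.3 equiv), −78 → 23 °C; then K2CO3, MeOH
Reagents that add atoms: none
Why: Negishi's one-flask conversion of a methyl ketone into a terminal alkyne (kinetic enolisation at CH3, O-phosphorylation, elimination) should give the C12≡C11 alkyne, and methanolysis frees the carbinol.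

Step 5
Reactants: 10 (3RS,5R)-2-methyl-5-(6-methylhepta-1,5-dien-2-yl)non-1-en-8-yn-3-ol
Product: 11 tributyl({[(3RS,5R)-2-methyl-5-(6-methylhepta-1,5-dien-2-yl)non-1-en-8-yn-3-yl]oxy}methyl)stannane
Conditions: KH, THF, 0 °C; Bu3SnCH2I, 0 → 23 °C
Reagents that add atoms: tributyl(iodomethyl)stannane, CCCC[Sn](CCCC)(CCCC)CI
Why: Williamson etherification of the potassium alkoxide with the reactive iodomethylstannane should give the stannylmethyl ether needed for the Still–Wittig shift.

Step 6
Reactants: 11 tributyl({[(3RS,5R)-2-methyl-5-(6-methylhepta-1,5-dien-2-yl)non-1-en-8-yn-3-yl]oxy}methyl)stannane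
Product: 13 (3Z,6R)-3-methyl-6-(6-methylhepta-1,5-dien-2-yl)dec-3-en-9-yn-1-ol, via lithiomethyl ether 12 (not isolated)
Conditions: n-BuLi (2.5 equiv), THF, −78 °C; H2O
Reagents that add atoms: none
Why: Still–Wittig rearrangement: tin–lithium exchange gives an α-alkoxymethyllithium whose [2,3]-sigmatropic shift, through the transition state with the carbinol substituent pseudoaxial, should give the Z olefin C3=C4 and the C6 primary alcohol from both carbinol epimers.

Step 7
Reactants: 13 (3Z,6R)-3-methyl-6-(6-methylhepta-1,5-dien-2-yl)dec-3-en-9-yn-1-ol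
Product: 15 (3Z,6R,9E)-10-iodo-3,9-dimethyl-6-(6-methylhepta-1,5-dien-2-yl)deca-3,9-dien-1-ol, via alkenylalane 14 (not isolated)
Conditions: Me3Al (3.5 equiv), Cp2ZrCl2 (25 mol %), CH2Cl2, 0 → 23 °C; then I2, THF, −30 °C; aq. potassium sodium tartrate
Reagents that add atoms: trimethylaluminium, C[Al](C)C; iodine, II
Why: Negishi zirconium-catalysed syn-carboalumination puts methyl on C12 and aluminium on C11 of the terminal alkyne, and iodinolysis with retention should give the E alkenyl iodide, the hydroxyl being carried as its aluminium alkoxide.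

Step 8
Reactants: 16 3-methylbut-3-en-1-ol
Product: 18 3-methylidene-4-(pyridin-2-ylsulfanyl)butan-1-ol, via dilithiated alcohol 17 (not isolated)
Conditions: n-BuLi (2.2 equiv), TMEDA, Et2O/hexane, 0 → 23 °C; (2-PyS)2, THF, −78 °C; H2O
Reagents that add atoms: 2,2'-dipyridyl disulfide, c1ccc(nc1)SSc1ccccn1
Why: Allylic lithiation of the alkoxide of isoprenol gives a 2-substituted allyllithium with equivalent termini, and its sulfenylation by the disulfide should give the 2-pyridyl allyl sulfide that carries C7 to C10 and C19.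

Step 9
Reactants: 18 3-methylidene-4-(pyridin-2-ylsulfanyl)butan-1-ol
Product: 19 2-[(4-iodo-2-methylidenebutyl)sulfanyl]pyridine
Conditions: I2, PPh3, imidazole, CH2Cl2, 0 °C
Reagents that add atoms: iodine, II
Why: Garegg–Samuelsson (Appel-type) iodination should convert the primary alcohol into the primary iodide by SN2 displacement of the oxyphosphonium group.

Step 10
Reactants: 15 (3Z,6R,9E)-10-iodo-3,9-dimethyl-6-(6-methylhepta-1,5-dien-2-yl)deca-3,9-dien-1-ol; 19 2-[(4-iodo-2-methylidenebutyl)sulfanyl]pyridine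
Product: 21 (3Z,6R,9E)-3,9-dimethyl-6-(6-methylhepta-1,5-dien-2-yl)-13-methylidene-14-(pyridin-2-ylsulfanyl)tetradeca-3,9-dien-1-ol, via alkylzinc iodide 20 (not isolated)
Conditions: 19, Zn dust, LiCl, THF, 30 °C; then 15, Pd(dppf)Cl2 (5 mol %), THF/DMA, 40 °C
Reagents that add atoms: none
Why: Zinc insertion into the alkyl iodide followed by Negishi sp3–sp2 cross-coupling should form C10–C11 with retention of the E geometry, the thioether and the free hydroxyl being tolerated by the organozinc.

Step 11
Reactants: 21 (3Z,6R,9E)-3,9-dimethyl-6-(6-methylhepta-1,5-dien-2-yl)-13-methylidene-14-(pyridin-2-ylsulfanyl)tetradeca-3,9-dien-1-ol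
Product: 22 2-{[(5E,9R,11Z)-14-iodo-6,12-dimethyl-9-(6-methylhepta-1,5-dien-2-yl)-2-methylidenetetradeca-5,11-dien-1-yl]sulfanyl}pyridine
Conditions: I2, PPh3, imidazole, CH2Cl2, 0 °C; used at once
Reagents that add atoms: iodine, II
Why: Garegg–Samuelsson iodination of the homoallylic primary alcohol should give the C6 iodide that serves as the electrophile of the ring closure.

Step 12
Reactants: 22 2-{[(5E,9R,11Z)-14-iodo-6,12-dimethyl-9-(6-methylhepta-1,5-dien-2-yl)-2-methylidenetetradeca-5,11-dien-1-yl]sulfanyl}pyridine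
Product: 24 2-{[(1RS,4Z,7R,10E)-4,10-dimethyl-7-(6-methylhepta-1,5-dien-2-yl)-14-methylidenecyclotetradeca-4,10-dien-1-yl]sulfanyl}pyridine, via lithiated sulfide 23 (not isolated)
Conditions: LiN(i-Pr)2 (1.1 equiv), THF (0.002 M), −78 → −20 °C; H2O
Reagents that add atoms: none
Why: The amide base removes the proton between sulfur and the C8=C19 methylidene to give a lithium-chelated α-thio allyl anion, which displaces the primary iodide at C6 in an intramolecular SN2 reaction; the closest known reaction type is the Biellmann alkylation of lithiated allyl sulfides, which has served for ring closure of 14-membered terpenoid carbocycles. The ring, the only one of the target, is closed in the 14-exo-tet mode at a bond between two sp3 carbons, so no double bond has to form in a cyclic transition state. The new stereocentre at C7 need not be controlled, since both epimers give the same olefin in step 13. The selectivities needed are α- over γ-alkylation, secured by N–Li chelation of the 2-pyridylthio group that holds lithium at the sulfur-bearing carbon, and ring closure over oligomerisation, secured by high dilution. One equivalent of an amide base is used so that neither halogen–lithium exchange nor elimination of the homoallylic iodide competes, and the C1 stereocentre and the Z and E olefins, which are remote from both reacting carbons, are not touched.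

Step 13
Reactants: 24 2-{[(1RS,4Z,7R,10E)-4,10-dimethyl-7-(6-methylhepta-1,5-dien-2-yl)-14-methylidenecyclotetradeca-4,10-dien-1-yl]sulfanyl}pyridine
Product: 27 [(1E,5Z,8R,11E)-5,11-dimethyl-8-(6-methylhepta-1,5-dien-2-yl)cyclotetradeca-1,5,11-trien-1-yl]methanol, via allylic sulfoxide 25 (not isolated), via sulfenate ester 26 (not isolated)
Conditions: mCPBA (1.0 equiv), CH2Cl2, −78 °C; then Et2NH, MeOH, 23 °C
Reagents that add atoms: 3-chloroperbenzoic acid, OOC(=O)c1cccc(Cl)c1
Why: Chemoselective S-oxidation at low temperature and Mislow–Evans [2,3]-sigmatropic sulfoxide–sulfenate rearrangement, with diethylamine as thiophile, should move the heteroatom from C7 to C19 as hydroxyl and form C7=C8 with the E geometry (C6 and C9 cis) that 2-substituted allyl sulfoxides favour, both C7 epimers converging on one product.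

Compound list
1 | (1S,2S,4R)-1-methyl-4-(prop-1-en-2-yl)cyclohexane-1,2-diol (limonene-1,2-diol) | CC(=C)[C@@H]1CC[C@](C)(O)[C@@H](O)C1 | starting material
2 | 1-bromo-3-methylbut-2-ene (prenyl bromide) | CC(C)=CCBr | starting material
3 | trilithiated diol (dilithium alkoxide of 1 lithiated at the isopropenyl methyl) | [Li]CC(=C)[C@@H]1CC[C@](C)(O[Li])[C@@H](O[Li])C1 | intermediate
4 | (1S,2S,4R)-1-methyl-4-(6-methylhepta-1,5-dien-2-yl)cyclohexane-1,2-diol | CC(C)=CCCC(=C)[C@@H]1CC[C@](C)(O)[C@@H](O)C1 | intermediate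
5 | (3R)-3-(6-methylhepta-1,5-dien-2-yl)-6-oxoheptanal | CC(C)=CCCC(=C)[C@H](CCC(C)=O)CC=O | intermediate
6 | bromomagnesium alkoxide of (5R,7RS)-7-hydroxy-8-methyl-5-(6-methylhepta-1,5-dien-2-yl)non-8-en-2-one | CC(C)=CCCC(=C)[C@H](CCC(C)=O)CC(O[Mg]Br)C(C)=C | intermediate
7 | (5R,7RS)-8-methyl-5-(6-methylhepta-1,5-dien-2-yl)-7-[(trimethylsilyl)oxy]non-8-en-2-one | CC(C)=CCCC(=C)[C@H](CCC(C)=O)CC(O[Si](C)(C)C)C(C)=C | intermediate
8 | diethyl (5R,7RS)-8-methyl-5-(6-methylhepta-1,5-dien-2-yl)-7-[(trimethylsilyl)oxy]nona-1,8-dien-2-yl phosphate | CC(C)=CCCC(=C)[C@H](CCC(=C)OP(=O)(OCC)OCC)CC(O[Si](C)(C)C)C(C)=C | intermediate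
9 | trimethyl{[(3RS,5R)-2-methyl-5-(6-methylhepta-1,5-dien-2-yl)non-1-en-8-yn-3-yl]oxy}silane | CC(C)=CCCC(=C)[C@H](CCC#C)CC(O[Si](C)(C)C)C(C)=C | intermediate
10 | (3RS,5R)-2-methyl-5-(6-methylhepta-1,5-dien-2-yl)non-1-en-8-yn-3-ol | CC(C)=CCCC(=C)[C@H](CCC#C)CC(O)C(C)=C | intermediate
11 | tributyl({[(3RS,5R)-2-methyl-5-(6-methylhepta-1,5-dien-2-yl)non-1-en-8-yn-3-yl]oxy}methyl)stannane | CC(C)=CCCC(=C)[C@H](CCC#C)CC(OC[Sn](CCCC)(CCCC)CCCC)C(C)=C | intermediate
12 | lithiomethyl ether of 10 (acetylide also lithiated) | CC(C)=CCCC(=C)[C@H](CCC#C[Li])CC(OC[Li])C(C)=C | intermediate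
13 | (3Z,6R)-3-methyl-6-(6-methylhepta-1,5-dien-2-yl)dec-3-en-9-yn-1-ol | CC(C)=CCCC(=C)[C@H](CCC#C)C/C=C(/C)CCO | intermediate
14 | (E)-alkenyl(dimethyl)alane from 13 (hydroxyl as dimethylaluminium alkoxide) | CC(C)=CCCC(=C)[C@H](CC/C(C)=C/[Al](C)C)C/C=C(/C)CCO[Al](C)C | intermediate
15 | (3Z,6R,9E)-10-iodo-3,9-dimethyl-6-(6-methylhepta-1,5-dien-2-yl)deca-3,9-dien-1-ol | CC(C)=CCCC(=C)[C@H](CC/C(C)=C/I)C/C=C(/C)CCO | intermediate
16 | 3-methylbut-3-en-1-ol (isoprenol) | CC(=C)CCO | starting material
17 | dilithiated 3-methylbut-3-en-1-ol (lithium alkoxide, allyllithium) | [Li]CC(=C)CCO[Li] | intermediate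
18 | 3-methylidene-4-(pyridin-2-ylsulfanyl)butan-1-ol | OCCC(=C)CSc1ccccn1 | intermediate
19 | 2-[(4-iodo-2-methylidenebutyl)sulfanyl]pyridine | ICCC(=C)CSc1ccccn1 | intermediate
20 | iodo[3-methylidene-4-(pyridin-2-ylsulfanyl)butyl]zinc | I[Zn]CCC(=C)CSc1ccccn1 | intermediate
21 | (3Z,6R,9E)-3,9-dimethyl-6-(6-methylhepta-1,5-dien-2-yl)-13-methylidene-14-(pyridin-2-ylsulfanyl)tetradeca-3,9-dien-1-ol | CC(C)=CCCC(=C)[C@H](CC/C(C)=C/CCC(=C)CSc1ccccn1)C/C=C(/C)CCO | intermediate
22 | 2-{[(5E,9R,11Z)-14-iodo-6,12-dimethyl-9-(6-methylhepta-1,5-dien-2-yl)-2-methylidenetetradeca-5,11-dien-1-yl]sulfanyl}pyridine | CC(C)=CCCC(=C)[C@H](CC/C(C)=C/CCC(=C)CSc1ccccn1)C/C=C(/C)CCI | intermediate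
23 | α-lithio derivative of 22 (lithium on the sulfur-bearing carbon) | CC(C)=CCCC(=C)[C@H](CC/C(C)=C/CCC(=C)C([Li])Sc1ccccn1)C/C=C(/C)CCI | intermediate
24 | 2-{[(1RS,4Z,7R,10E)-4,10-dimethyl-7-(6-methylhepta-1,5-dien-2-yl)-14-methylidenecyclotetradeca-4,10-dien-1-yl]sulfanyl}pyridine | C=C(CCC=C(C)C)[C@H]1C/C=C(/C)CCC(Sc2ccccn2)C(=C)CC/C=C(\C)CC1 | intermediate
25 | 2-{[(1RS,4Z,7R,10E)-4,10-dimethyl-7-(6-methylhepta-1,5-dien-2-yl)-14-methylidenecyclotetradeca-4,10-dien-1-yl]sulfinyl}pyridine | C=C(CCC=C(C)C)[C@H]1C/C=C(/C)CCC(S(=O)c2ccccn2)C(=C)CC/C=C(\C)CC1 | intermediate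
26 | [(1E,5Z,8R,11E)-5,11-dimethyl-8-(6-methylhepta-1,5-dien-2-yl)cyclotetradeca-1,5,11-trien-1-yl]methyl pyridine-2-sulfenate | C=C(CCC=C(C)C)[C@H]1C/C=C(/C)CC/C=C(/COSc2ccccn2)CC/C=C(\C)CC1 | intermediate
27 | [(1E,5Z,8R,11E)-5,11-dimethyl-8-(6-methylhepta-1,5-dien-2-yl)cyclotetradeca-1,5,11-trien-1-yl]methanol (CNP0237384.1) | C=C(CCC=C(C)C)[C@H]1C/C=C(/C)CC/C=C(/CO)CC/C=C(\C)CC1 | target

Total step count: 13. Longest linear sequence: 11 steps (steps 1 to 7 and 10 to 13, from 1).

Steps most likely to fail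

Step 12 (ring closure). What may go wrong: alkylation between two molecules may outrun the 14-membered ring closure, the anion may attack through its unsubstituted γ-terminus, or the base may eliminate the homoallylic iodide. The fallback would form the C6–C7 bond between two molecules and close the ring at C10–C11 by a palladium-catalysed coupling; it sets out from 15 and comes back at 24. 15 would be converted (I2, PPh3, imidazole) into (1E,5R,7Z)-1,10-diiodo-2,8-dimethyl-5-(6-methylhepta-1,5-dien-2-yl)deca-1,7-diene F3, and 18 (MeSO2Cl, Et3N; then LiCl) into 2-[(4-chloro-2-methylidenebutyl)sulfanyl]pyridine F4. Lithiated F4 (n-BuLi, THF, −78 °C) would displace the primary iodide of F3 to give 2-{[(4RS,7Z,10R,13E)-1-chloro-14-iodo-7,13-dimethyl-10-(6-methylhepta-1,5-dien-2-yl)-3-methylidenetetradeca-7,13-dien-4-yl]sulfanyl}pyridine F5. Halide exchange (NaI, acetone) would give 2-{[(4RS,7Z,10R,13E)-1,14-diiodo-7,13-dimethyl-10-(6-methylhepta-1,5-dien-2-yl)-3-methylidenetetradeca-7,13-dien-4-yl]sulfanyl}pyridine F6. Zinc (Zn dust, LiCl) would insert into the alkyl iodide only, to give the alkylzinc iodide F7, and Pd(dppf)Cl2 under high dilution would close the ring by Negishi coupling to 24.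

Step 1 (side chain on the diol). What may go wrong: the dialkoxide aggregate may resist or misdirect the allylic lithiation, and alkoxide oxygen may compete with carbon for the bromide. The fallback would mask the diol; it sets out from 1 and comes back at 5. 1 would be converted (2,2-dimethoxypropane, pyridinium tosylate) into (3aS,5R,7aS)-2,2,7a-trimethyl-5-(prop-1-en-2-yl)hexahydro-1,3-benzodioxole F1. Allylic metalation (n-BuLi, KOt-Bu, THF, −50 °C) and alkylation with 2 would give (3aS,5R,7aS)-2,2,7a-trimethyl-5-(6-methylhepta-1,5-dien-2-yl)hexahydro-1,3-benzodioxole F2. H5IO6 in THF/H2O would hydrolyse the acetal and cleave the glycol in one operation to 5.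

Step 13 (sulfoxide–sulfenate shift). What may go wrong: inside the ring the two envelope transition states may lie closer than in open chains, which would erode the geometry at C7=C8, and syn-elimination of the pyridyl sulfoxide towards C6 may compete. The fallback would run the shift on the open chain, where its E preference rests on acyclic precedent, and close the ring afterwards at C10–C11; it sets out from 15 and comes back at 27. F5, reached from 15 through F3 as described above, would be oxidised and rearranged (mCPBA, −78 °C; Et2NH, MeOH) to (2E,6Z,9R,12E)-2-(2-chloroethyl)-13-iodo-6,12-dimethyl-9-(6-methylhepta-1,5-dien-2-yl)trideca-2,6,12-trien-1-ol F8. NaI in acetone would give (2E,6Z,9R,12E)-13-iodo-2-(2-iodoethyl)-6,12-dimethyl-9-(6-methylhepta-1,5-dien-2-yl)trideca-2,6,12-trien-1-ol F9. Zinc insertion into the alkyl iodide would give the alkylzinc iodide F10, and Pd(dppf)Cl2 under high dilution would close the ring to 27.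

Further compounds
F1 | step 1 | (3aS,5R,7aS)-2,2,7a-trimethyl-5-(prop-1-en-2-yl)hexahydro-1,3-benzodioxole | CC(=C)[C@@H]1CC[C@]2(C)OC(C)(C)O[C@H]2C1
F2 | step 1 | (3aS,5R,7aS)-2,2,7a-trimethyl-5-(6-methylhepta-1,5-dien-2-yl)hexahydro-1,3-benzodioxole | CC(C)=CCCC(=C)[C@@H]1CC[C@]2(C)OC(C)(C)O[C@H]2C1
F3 | step 12 | (1E,5R,7Z)-1,10-diiodo-2,8-dimethyl-5-(6-methylhepta-1,5-dien-2-yl)deca-1,7-diene | CC(C)=CCCC(=C)[C@H](CC/C(C)=C/I)C/C=C(/C)CCI
F4 | step 12 | 2-[(4-chloro-2-methylidenebutyl)sulfanyl]pyridine | ClCCC(=C)CSc1ccccn1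
F5 | step 12 | 2-{[(4RS,7Z,10R,13E)-1-chloro-14-iodo-7,13-dimethyl-10-(6-methylhepta-1,5-dien-2-yl)-3-methylidenetetradeca-7,13-dien-4-yl]sulfanyl}pyridine | CC(C)=CCCC(=C)[C@H](CC/C(C)=C/I)C/C=C(/C)CCC(Sc1ccccn1)C(=C)CCCl
F6 | step 12 | 2-{[(4RS,7Z,10R,13E)-1,14-diiodo-7,13-dimethyl-10-(6-methylhepta-1,5-dien-2-yl)-3-methylidenetetradeca-7,13-dien-4-yl]sulfanyl}pyridine | CC(C)=CCCC(=C)[C@H](CC/C(C)=C/I)C/C=C(/C)CCC(Sc1ccccn1)C(=C)CCI
F7 | step 12 | alkylzinc iodide formed from F6 at the primary carbon | CC(C)=CCCC(=C)[C@H](CC/C(C)=C/I)C/C=C(/C)CCC(Sc1ccccn1)C(=C)CC[Zn]I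
F8 | step 13 | (2E,6Z,9R,12E)-2-(2-chloroethyl)-13-iodo-6,12-dimethyl-9-(6-methylhepta-1,5-dien-2-yl)trideca-2,6,12-trien-1-ol | CC(C)=CCCC(=C)[C@H](CC/C(C)=C/I)C/C=C(/C)CC/C=C(/CO)CCCl
F9 | step 13 | (2E,6Z,9R,12E)-13-iodo-2-(2-iodoethyl)-6,12-dimethyl-9-(6-methylhepta-1,5-dien-2-yl)trideca-2,6,12-trien-1-ol | CC(C)=CCCC(=C)[C@H](CC/C(C)=C/I)C/C=C(/C)CC/C=C(/CO)CCI
F10 | step 13 | alkylzinc iodide formed from F9 at the primary carbon | CC(C)=CCCC(=C)[C@H](CC/C(C)=C/I)C/C=C(/C)CC/C=C(/CO)CC[Zn]I
A1 | direct plan | (4E)-7-chloro-4-methylhept-4-en-1-yl N,N-diisopropylcarbamate | ClCC/C=C(\C)CCCOC(=O)N(C(C)C)C(C)C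
A2 | direct plan | 2-[(2Z)-6,6-dimethoxy-3-methylhex-2-en-1-yl]-4,4,5,5-tetramethyl-1,3,2-dioxaborolane | CC1(C)OB(C/C=C(/C)CCC(OC)OC)OC1(C)C
A3 | direct plan | 2-[(3E,7R,9Z)-1-chloro-13,13-dimethoxy-4,10-dimethyltrideca-3,9-dien-7-yl]-4,4,5,5-tetramethyl-1,3,2-dioxaborolane | CC1(C)OB([C@H](CC/C(C)=C/CCCl)C/C=C(/C)CCC(OC)OC)OC1(C)C
A4 | direct plan | ethyl (5E,9R,11Z)-2-(diethoxyphosphoryl)-6,12-dimethyl-9-(6-methylhepta-1,5-dien-2-yl)-15-oxopentadeca-5,11-dienoate | C=C(CCC=C(C)C)[C@H](CC/C(C)=C/CCC(C(=O)OCC)P(=O)(OCC)OCC)C/C=C(/C)CCC=O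
A5 | direct plan | ethyl (1E,5Z,8R,11E)-5,11-dimethyl-8-(6-methylhepta-1,5-dien-2-yl)cyclotetradeca-1,5,11-triene-1-carboxylate | C=C(CCC=C(C)C)[C@H]1C/C=C(/C)CC/C=C(/C(=O)OCC)CC/C=C(\C)CC1
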